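Plan
1. Retrosynthesis: the acrylate is cut at C11–C12 (enol triflate carbonylation) and at C7–C11 (Stille coupling), the 6-OH is taken back to a C6=C7 enone alkene, and C7 is then excised from ring B (bonds C6–C7 and C7–C8), which leaves a cyclopentene C5–C6=C8–C9–C10 fused trans to ring A plus one carbene carbon.
2. Enabling feature: in ring B the side-chain carbon C7 lies between the two oxygenated carbons C6 and C8, which is the pattern of a 7-bromoallyl cation captured by acetate. That cation forms when a C6/C7/C8 dibromocyclopropane opens, and C8 (next to the C9 methylene) is its accessible terminus.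
3. Forward order: ring A first (metathesis of a linalool-derived dienol, oxidation to enone 6), then a vinyl/allyl trans-difunctionalisation and a second metathesis give the trans-hydrindene, and ring B arises last by one-carbon ring expansion.
4. Stereochemistry: C4 from (R)-linalool; C5 by cuprate addition anti to the 4-silyloxy group; C10 by allylation anti to vinyl; C1 by axial hydride; C8 by α-face acetate capture; C6 by α-face borylcupration; C7 by equilibration of the acetyl group to equatorial.
5. Endgame: methyl ketone to enol triflate to methyl acrylate, then one desilylation.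

Key step: step 11

Remark: eudesmane locants (C1 to C15, β = face of the C10 methyl) are used for every ring carbon from compound 5 on, compounds 9 to 11 lack C7 so that C6 is bonded to C8, and commercial (R)-(−)-linalool is taken as enantiopure.

Step 1
Reactants: 1 (R)-(−)-linalool
Product: 2 (3R)-3,7-dimethyl-3-(triethylsilyloxy)octa-1,6-diene
Conditions: Et3SiOTf, 2,6-lutidine, CH2Cl2, −78 → 0 °C
Reagents that add atoms: triethylsilyl trifluoromethanesulfonate, CC[Si](CC)(CC)OS(=O)(=O)C(F)(F)F
Why: Silyl triflate O-silylation of the hindered tertiary allylic alcohol, which keeps the hydroxyl from opening the later epoxide and supplies the bulky group that steers step 6.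

Step 2
Reactants: 2 (3R)-3,7-dimethyl-3-(triethylsilyloxy)octa-1,6-diene
Product: 3 (3R)-6,7-epoxy-3,7-dimethyl-3-(triethylsilyloxy)oct-1-ene (both C6 epimers)
Conditions: mCPBA, CH2Cl2, 0 °C
Reagents that add atoms: 3-chloroperoxybenzoic acid, OOC(=O)c1cccc(Cl)c1
Why: Prilezhaev epoxidation is chemoselective for the electron-rich trisubstituted alkene over the vinyl group; the new stereocenter is not controlled and is erased in step 5.

Step 3
Reactants: 3 (3R)-6,7-epoxy-3,7-dimethyl-3-(triethylsilyloxy)oct-1-ene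
Product: 4 (6R)-2,6-dimethyl-6-(triethylsilyloxy)octa-1,7-dien-3-ol (both C3 epimers)
Conditions: Al(OiPr)3 (10 mol%), toluene, 110 °C
Reagents that add atoms: none
Why: Aluminium isopropoxide-catalysed isomerisation of the 2,2-dimethyloxirane to the allylic alcohol removes a methyl hydrogen syn to the coordinated oxygen and should give the secondary isopropenyl carbinol.

Step 4
Reactants: 4 (6R)-2,6-dimethyl-6-(triethylsilyloxy)octa-1,7-dien-3-ol
Product: 5 (4R)-2,4-dimethyl-4-(triethylsilyloxy)cyclohex-2-en-1-ol (both C1 epimers)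
Conditions: second-generation Grubbs catalyst RuCl2(H2IMes)(PCy3)(=CHPh) (5 mol%), CH2Cl2, 40 °C
Reagents that add atoms: none
Why: Ring-closing metathesis of the vinyl and isopropenyl groups closes ring A as the trisubstituted cyclohexene with loss of ethylene, the free allylic hydroxyl being tolerated.

Step 5
Reactants: 5 (4R)-2,4-dimethyl-4-(triethylsilyloxy)cyclohex-2-en-1-ol
Product: 6 (4R)-2,4-dimethyl-4-(triethylsilyloxy)cyclohex-2-en-1-one
Conditions: IBX (2-iodoxybenzoic acid), EtOAc, 75 °C
Reagents that add atoms: none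
Why: IBX oxidation of the allylic alcohol converges both epimers on one enone without touching the silyl ether.

Step 6
Reactants: 6 (4R)-2,4-dimethyl-4-(triethylsilyloxy)cyclohex-2-en-1-one
Product: 8 (2R,3R,4R)-2-allyl-2,4-dimethyl-4-(triethylsilyloxy)-3-vinylcyclohexan-1-one, via bromomagnesium enolate 7 (not isolated)
Conditions: CH2=CHMgBr, CuBr·SMe2 (15 mol%), THF, −40 °C; then allyl bromide, HMPA, −40 → 23 °C
Reagents that add atoms: vinylmagnesium bromide, C=C[Mg]Br; allyl bromide, C=CCBr
Why: Copper-catalysed conjugate addition should deliver vinyl to the β-carbon (C5) anti to the 4-silyloxy group, and the enolate is then C-allylated at C10 anti to the new vinyl group (conjugate addition–enolate alkylation), which sets the 5α-H/10β-methyl trans relationship.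

Step 7
Reactants: 8 (2R,3R,4R)-2-allyl-2,4-dimethyl-4-(triethylsilyloxy)-3-vinylcyclohexan-1-one
Product: 9 4α-(triethylsilyloxy)-7,11,12,13-tetranoreudesm-6(8)-en-1-one (trans-hydrindenone)
Conditions: second-generation Grubbs catalyst RuCl2(H2IMes)(PCy3)(=CHPh) (5 mol%), CH2Cl2, 40 °C
Reagents that add atoms: none
Why: Ring-closing metathesis of the trans-diequatorial vinyl and allyl groups closes the cyclopentene C5–C6=C8–C9–C10 with loss of ethylene and keeps the trans ring fusion set in step 6.

Step 8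
Reactants: 9 4α-(triethylsilyloxy)-7,11,12,13-tetranoreudesm-6(8)-en-1-one
Product: 10 4α-(triethylsilyloxy)-7,11,12,13-tetranoreudesm-6(8)-en-1β-ol
Conditions: NaBH4, MeOH, 0 °C
Reagents that add atoms: none
Why: Borohydride reduction with axial hydride delivery on the α face, anti to the adjacent axial C10 methyl, should give the equatorial 1β-alcohol.

Step 9
Reactants: 10 4α-(triethylsilyloxy)-7,11,12,13-tetranoreudesm-6(8)-en-1β-ol
Product: 11 1β-(tert-butyldimethylsilyloxy)-4α-(triethylsilyloxy)-7,11,12,13-tetranoreudesm-6(8)-ene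
Conditions: tBuMe2SiOTf, 2,6-lutidine, CH2Cl2, 0 °C
Reagents that add atoms: tert-butyldimethylsilyl trifluoromethanesulfonate, CC(C)(C)[Si](C)(C)OS(=O)(=O)C(F)(F)F
Why: Silyl triflate protection of the hindered neopentyl-type alcohol, needed because free hydroxyl reacts with dibromocarbene and could capture the cation of step 11.

Step 10
Reactants: 11 1β-(tert-butyldimethylsilyloxy)-4α-(triethylsilyloxy)-7,11,12,13-tetranoreudesm-6(8)-ene
Product: 12 7,7-dibromo-1β-(tert-butyldimethylsilyloxy)-4α-(triethylsilyloxy)-6,8-cyclo-11,12,13-trinoreudesmane (cyclopropane carbon C7 on the α face)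
Conditions: CHBr3, KOtBu, pentane, −10 → 23 °C
Reagents that add atoms: bromoform, BrC(Br)Br
Why: Dibromocarbene [2+1] cycloaddition to the cis-disubstituted cyclopentene should occur on the α face, anti to the angular C10 methyl; either face would lead to the same cation in step 11.

Step 11
Reactants: 12 7,7-dibromo-1β-(tert-butyldimethylsilyloxy)-4α-(triethylsilyloxy)-6,8-cyclo-11,12,13-trinoreudesmane
Product: 13 8α-acetoxy-7-bromo-1β-(tert-butyldimethylsilyloxy)-4α-(triethylsilyloxy)-11,12,13-trinoreudesm-6-ene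
Conditions: AgOAc (3 equiv), AcOH, 40 °C, dark
Reagents that add atoms: silver acetate, CC(=O)[O-].[Ag+]
Why: Silver ion abstracts the endo bromide of the gem-dibromocyclopropane while the C6–C8 σ-bond opens in a disrotatory 2π-electrocyclic process, so the five-membered ring C5–C6–C8–C9–C10 becomes the six-membered ring B as its 7-bromoallyl cation (C6–C7–C8), which acetate then captures. The closest known reaction type is the silver-promoted ring expansion of ring-fused 6,6-dibromobicyclo[3.1.0]hexanes to 2-bromocyclohex-2-enyl acetates. Ring B is not closed by a new ring bond but enlarged by one carbon: the carbene carbon C7 is inserted between C6 and C8 by electrocyclic ring opening. The only new stereocenter, C8, should be set by attack of acetate on the α face, anti to the axial C10 methyl that covers the β face of this terminus. The step needs capture at C8 and not at C6, and the substrate secures this: C8 is flanked by the C9 methylene, whereas C6 is shielded by C5 with its two quaternary neighbours and by the syn-axial 4β and 10β methyls. The exo bromine stays on C7 as the vinyl bromide for step 12, and the new C6=C7 alkene is the handle for step 13.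

Step 12
Reactants: 13 8α-acetoxy-7-bromo-1β-(tert-butyldimethylsilyloxy)-4α-(triethylsilyloxy)-11,12,13-trinoreudesm-6-ene
Product: 15 8α-acetoxy-1β-(tert-butyldimethylsilyloxy)-4α-(triethylsilyloxy)-12-noreudesm-6-en-11-one, via dienyl ether 14 (not isolated)
Conditions: CH2=C(OEt)SnBu3, PdCl2(PPh3)2 (5 mol%), toluene, 90 °C; then 0.5 M HCl, THF, 0 °C
Reagents that add atoms: tributyl(1-ethoxyvinyl)stannane, C=C(OCC)[Sn](CCCC)(CCCC)CCCC; water, O
Why: Stille coupling of the vinyl bromide (oxidative addition into C–Br should outpace ionisation of the hindered allylic acetate) followed by acid hydrolysis of the enol ether gives the methyl ketone; no stereocenter is touched.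

Step 13
Reactants: 15 8α-acetoxy-1β-(tert-butyldimethylsilyloxy)-4α-(triethylsilyloxy)-12-noreudesm-6-en-11-one
Product: 17 8α-acetoxy-6α-hydroxy-1β-(tert-butyldimethylsilyloxy)-4α-(triethylsilyloxy)-12-noreudesman-11-one, via boronate 16 (not isolated)
Conditions: B2pin2, CuCl (10 mol%), bis[2-(diphenylphosphino)phenyl] ether (10 mol%), NaOtBu (20 mol%), MeOH (2 equiv), THF, 23 °C; then NaBO3·4H2O, THF/H2O, 0 → 23 °C
Reagents that add atoms: sodium perborate, [Na+].[O-]OB=O
Why: Copper-catalysed conjugate borylation: syn borylcupration of the enone from the α face (the β face of C6 is covered by the 4β and 10β methyls) places boron at C6, protonation and base equilibration should leave the C7 acetyl equatorial (β), and perborate oxidation replaces boron by hydroxyl with retention.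

Step 14
Reactants: 17 8α-acetoxy-6α-hydroxy-1β-(tert-butyldimethylsilyloxy)-4α-(triethylsilyloxy)-12-noreudesman-11-one
Product: 18 8α-acetoxy-1β-(tert-butyldimethylsilyloxy)-4α,6α-bis(triethylsilyloxy)-12-noreudesman-11-one
Conditions: Et3SiOTf, 2,6-lutidine, CH2Cl2, −78 °C
Reagents that add atoms: triethylsilyl trifluoromethanesulfonate, CC[Si](CC)(CC)OS(=O)(=O)C(F)(F)F
Why: Silyl triflate protection of the hindered 6α-hydroxyl at low temperature, so that the next step meets only one acidic site besides the methyl ketone.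

Step 15
Reactants: 18 8α-acetoxy-1β-(tert-butyldimethylsilyloxy)-4α,6α-bis(triethylsilyloxy)-12-noreudesman-11-one
Product: 20 8α-acetoxy-1β-(tert-butyldimethylsilyloxy)-4α,6α-bis(triethylsilyloxy)-12-noreudesm-11(13)-en-11-yl trifluoromethanesulfonate, via potassium enolate 19 (not isolated)
Conditions: KN(SiMe3)2 added to 18 and PhNTf2, THF, −78 °C
Reagents that add atoms: N-phenylbis(trifluoromethanesulfonimide), O=S(=O)(N(c1ccccc1)S(=O)(=O)C(F)(F)F)C(F)(F)F
Why: Kinetic enolisation of the methyl ketone at the unhindered CH3 and O-triflation of the enolate as it forms; the C7–H between two oxygenated carbons is not removed, so C7 and both β-oxygens are kept.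

Step 16
Reactants: 20 8α-acetoxy-1β-(tert-butyldimethylsilyloxy)-4α,6α-bis(triethylsilyloxy)-12-noreudesm-11(13)-en-11-yl trifluoromethanesulfonate
Product: 21 methyl 8α-acetoxy-1β-(tert-butyldimethylsilyloxy)-4α,6α-bis(triethylsilyloxy)eudesm-11(13)-en-12-oate
Conditions: Pd(OAc)2 (10 mol%), PPh3 (20 mol%), Et3N, CO (1 atm), MeOH/DMF, 40 °C
Reagents that add atoms: carbon monoxide, [C-]#[O+]; methanol, CO
Why: Palladium-catalysed methoxycarbonylation of the enol triflate (oxidative addition, CO insertion, methanolysis) gives the 2-substituted acrylate and adds C12 without touching C7.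

Step 17
Reactants: 21 methyl 8α-acetoxy-1β-(tert-butyldimethylsilyloxy)-4α,6α-bis(triethylsilyloxy)eudesm-11(13)-en-12-oate
Product: 22 methyl 8α-acetoxy-1β,4α,6α-trihydroxyeudesm-11(13)-en-12-oate (CNP0272656.1)
Conditions: HF·pyridine, pyridine, THF, 0 → 40 °C
Reagents that add atoms: none
Why: Fluoride-mediated cleavage of the three silyl ethers under buffered acidic conditions should leave the acetate, the acrylate and the tertiary alcohol intact, and the rigid diequatorial 6,8-arrangement prevents acetyl migration.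

Compound list
1 | (R)-(−)-linalool, (3R)-3,7-dimethylocta-1,6-dien-3-ol | C=C[C@](C)(O)CCC=C(C)C | starting material
2 | (3R)-3,7-dimethyl-3-(triethylsilyloxy)octa-1,6-diene | C=C[C@](C)(O[Si](CC)(CC)CC)CCC=C(C)C | intermediate
3 | (3R)-6,7-epoxy-3,7-dimethyl-3-(triethylsilyloxy)oct-1-ene, both C6 epimers | C=C[C@](C)(O[Si](CC)(CC)CC)CCC1OC1(C)C | intermediate
4 | (6R)-2,6-dimethyl-6-(triethylsilyloxy)octa-1,7-dien-3-ol, both C3 epimers | C=C[C@](C)(O[Si](CC)(CC)CC)CCC(O)C(C)=C | intermediate
5 | (4R)-2,4-dimethyl-4-(triethylsilyloxy)cyclohex-2-en-1-ol, both C1 epimers | CC1=C[C@](C)(O[Si](CC)(CC)CC)CCC1O | intermediate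
6 | (4R)-2,4-dimethyl-4-(triethylsilyloxy)cyclohex-2-en-1-one | CC1=C[C@](C)(O[Si](CC)(CC)CC)CCC1=O | intermediate
7 | bromomagnesium enolate of the vinyl adduct of 6 (vinyl trans to the silyloxy group) | C=C[C@@H]1C(C)=C(O[Mg]Br)CC[C@@]1(C)O[Si](CC)(CC)CC | intermediate (not isolated)
8 | (2R,3R,4R)-2-allyl-2,4-dimethyl-4-(triethylsilyloxy)-3-vinylcyclohexan-1-one (vinyl trans to allyl and trans to the silyloxy group) | C=C[C@@H]1[C@@](C)(CC=C)C(=O)CC[C@@]1(C)O[Si](CC)(CC)CC | intermediate
9 | 4α-(triethylsilyloxy)-7,11,12,13-tetranoreudesm-6(8)-en-1-one (trans-hydrindenone; 5α-H, 10β-CH3, 4β-CH3) | C1=C[C@@H]2[C@@](C)(C1)C(=O)CC[C@@]2(C)O[Si](CC)(CC)CC | intermediate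
10 | 4α-(triethylsilyloxy)-7,11,12,13-tetranoreudesm-6(8)-en-1β-ol | C1=C[C@@H]2[C@@](C)(C1)[C@H](O)CC[C@@]2(C)O[Si](CC)(CC)CC | intermediate
11 | 1β-(tert-butyldimethylsilyloxy)-4α-(triethylsilyloxy)-7,11,12,13-tetranoreudesm-6(8)-ene | C1=C[C@@H]2[C@@](C)(C1)[C@H](O[Si](C)(C)C(C)(C)C)CC[C@@]2(C)O[Si](CC)(CC)CC | intermediate
12 | 7,7-dibromo-1β-(tert-butyldimethylsilyloxy)-4α-(triethylsilyloxy)-6,8-cyclo-11,12,13-trinoreudesmane (C7 on the α face, 6β-H, 8β-H) | BrC1(Br)[C@@H]3[C@@H]2[C@@](C)(C[C@H]13)[C@H](O[Si](C)(C)C(C)(C)C)CC[C@@]2(C)O[Si](CC)(CC)CC | intermediate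
13 | 8α-acetoxy-7-bromo-1β-(tert-butyldimethylsilyloxy)-4α-(triethylsilyloxy)-11,12,13-trinoreudesm-6-ene | BrC1=C[C@@H]2[C@@](C)(C[C@@H]1OC(C)=O)[C@H](O[Si](C)(C)C(C)(C)C)CC[C@@]2(C)O[Si](CC)(CC)CC | intermediate
14 | 8α-acetoxy-11-ethoxy-1β-(tert-butyldimethylsilyloxy)-4α-(triethylsilyloxy)-12-noreudesma-6,11(13)-diene | C=C(OCC)C1=C[C@@H]2[C@@](C)(C[C@@H]1OC(C)=O)[C@H](O[Si](C)(C)C(C)(C)C)CC[C@@]2(C)O[Si](CC)(CC)CC | intermediate (not isolated)
15 | 8α-acetoxy-1β-(tert-butyldimethylsilyloxy)-4α-(triethylsilyloxy)-12-noreudesm-6-en-11-one | CC(=O)C1=C[C@@H]2[C@@](C)(C[C@@H]1OC(C)=O)[C@H](O[Si](C)(C)C(C)(C)C)CC[C@@]2(C)O[Si](CC)(CC)CC | intermediate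
16 | 8α-acetoxy-6α-(4,4,5,5-tetramethyl-1,3,2-dioxaborolan-2-yl)-1β-(tert-butyldimethylsilyloxy)-4α-(triethylsilyloxy)-12-noreudesman-11-one (7α-H) | CC(=O)[C@H]1[C@H](B3OC(C)(C)C(C)(C)O3)[C@@H]2[C@@](C)(C[C@@H]1OC(C)=O)[C@H](O[Si](C)(C)C(C)(C)C)CC[C@@]2(C)O[Si](CC)(CC)CC | intermediate (not isolated)
17 | 8α-acetoxy-6α-hydroxy-1β-(tert-butyldimethylsilyloxy)-4α-(triethylsilyloxy)-12-noreudesman-11-one (7α-H, acetyl β) | CC(=O)[C@H]1[C@H](O)[C@@H]2[C@@](C)(C[C@@H]1OC(C)=O)[C@H](O[Si](C)(C)C(C)(C)C)CC[C@@]2(C)O[Si](CC)(CC)CC | intermediate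
18 | 8α-acetoxy-1β-(tert-butyldimethylsilyloxy)-4α,6α-bis(triethylsilyloxy)-12-noreudesman-11-one | CC(=O)[C@H]1[C@H](O[Si](CC)(CC)CC)[C@@H]2[C@@](C)(C[C@@H]1OC(C)=O)[C@H](O[Si](C)(C)C(C)(C)C)CC[C@@]2(C)O[Si](CC)(CC)CC | intermediate
19 | potassium C11–C13 enolate of 18 | [K+].C=C([O-])[C@H]1[C@H](O[Si](CC)(CC)CC)[C@@H]2[C@@](C)(C[C@@H]1OC(C)=O)[C@H](O[Si](C)(C)C(C)(C)C)CC[C@@]2(C)O[Si](CC)(CC)CC | intermediate (not isolated)
20 | 8α-acetoxy-1β-(tert-butyldimethylsilyloxy)-4α,6α-bis(triethylsilyloxy)-12-noreudesm-11(13)-en-11-yl trifluoromethanesulfonate | C=C(OS(=O)(=O)C(F)(F)F)[C@H]1[C@H](O[Si](CC)(CC)CC)[C@@H]2[C@@](C)(C[C@@H]1OC(C)=O)[C@H](O[Si](C)(C)C(C)(C)C)CC[C@@]2(C)O[Si](CC)(CC)CC | intermediate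
21 | methyl 8α-acetoxy-1β-(tert-butyldimethylsilyloxy)-4α,6α-bis(triethylsilyloxy)eudesm-11(13)-en-12-oate | C=C(C(=O)OC)[C@H]1[C@H](O[Si](CC)(CC)CC)[C@@H]2[C@@](C)(C[C@@H]1OC(C)=O)[C@H](O[Si](C)(C)C(C)(C)C)CC[C@@]2(C)O[Si](CC)(CC)CC | intermediate
22 | methyl 8α-acetoxy-1β,4α,6α-trihydroxyeudesm-11(13)-en-12-oate (5α-H, 7α-H, 10β-CH3, 4β-CH3) | C=C(C(=O)OC)[C@H]1[C@H](O)[C@@H]2[C@@](C)(C[C@@H]1OC(C)=O)[C@H](O)CC[C@@]2(C)O | target

Total step count: 17. Longest linear sequence: 17 steps (fully linear from 1).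

Steps most likely to fail

Step 11. Acetate may attack the allyl cation on the β face of C8 or at C6, and warm acetic acid may cleave the tertiary silyl ether. The fallback sets out from 12: silver perchlorate AgClO4 with CaCO3 in aqueous acetone should open the cyclopropane to the allylic alcohols 7-bromo-1β-(tert-butyldimethylsilyloxy)-4α-(triethylsilyloxy)-11,12,13-trinoreudesm-6-en-8-ol F1 as a mixture of C8 epimers. IBX oxidation converges them on the bromoenone F2. Corey–Bakshi–Shibata reduction with the (R)-2-methyl-CBS-oxazaborolidine and BH3·SMe2, under reagent control with hydride delivered to the β face, should give the 8α-alcohol F3. Acetylation with Ac2O, pyridine and DMAP comes back to the route at 13.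

Step 13. Borylcupration at the crowded C6 may be slow, and the copper enolate may eliminate the C8 acetate. The fallback sets out from 15: nucleophilic epoxidation with tBuOOH and DBU in CH2Cl2 should give the 6α,7α-epoxy ketone F4 by attack on the open α face. Reductive opening of the Cα–O bond with sodium phenylselenide (from PhSeSePh and NaBH4 in EtOH with AcOH) then gives the β-hydroxy ketone with the acetyl group equatorial, which is 17.

Step 6. The hindered bromomagnesium enolate may undergo O-allylation or proton transfer in place of C-allylation at the quaternary centre. The fallback sets out from 6: the same copper-catalysed vinyl addition is run, but the enolate is trapped with allyl chloroformate as the allyl enol carbonate F5, which is isolated. Decarboxylative Tsuji allylation with Pd(PPh3)4 (zerovalent palladium) in THF then forms the C10–allyl bond anti to the vinyl group and comes back to the route at 8.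

Further compounds
F1 | step 11 | 7-bromo-1β-(tert-butyldimethylsilyloxy)-4α-(triethylsilyloxy)-11,12,13-trinoreudesm-6-en-8-ol, both C8 epimers | BrC1=C[C@@H]2[C@@](C)(CC1O)[C@H](O[Si](C)(C)C(C)(C)C)CC[C@@]2(C)O[Si](CC)(CC)CC
F2 | step 11 | 7-bromo-1β-(tert-butyldimethylsilyloxy)-4α-(triethylsilyloxy)-11,12,13-trinoreudesm-6-en-8-one | BrC1=C[C@@H]2[C@@](C)(CC1=O)[C@H](O[Si](C)(C)C(C)(C)C)CC[C@@]2(C)O[Si](CC)(CC)CC
F3 | step 11 | 7-bromo-1β-(tert-butyldimethylsilyloxy)-4α-(triethylsilyloxy)-11,12,13-trinoreudesm-6-en-8α-ol | BrC1=C[C@@H]2[C@@](C)(C[C@@H]1O)[C@H](O[Si](C)(C)C(C)(C)C)CC[C@@]2(C)O[Si](CC)(CC)CC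
F4 | step 13 | 8α-acetoxy-6α,7α-epoxy-1β-(tert-butyldimethylsilyloxy)-4α-(triethylsilyloxy)-12-noreudesman-11-one | CC(=O)[C@]12O[C@@H]2[C@@H]3[C@@](C)(C[C@@H]1OC(C)=O)[C@H](O[Si](C)(C)C(C)(C)C)CC[C@@]3(C)O[Si](CC)(CC)CC
F5 | step 6 | allyl enol carbonate of the vinyl adduct of 6 (O-allyloxycarbonyl derivative of enolate 7) | C=C[C@@H]1C(C)=C(OC(=O)OCC=C)CC[C@@]1(C)O[Si](CC)(CC)CC
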